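A direct plan would join two ready-made benzene rings at the aryl–CH2 bond. Methyl 6-chloro-2,4-dihydroxy-3-methylbenzoate A1, built by two ortho-lithiations and an ether cleavage, would be coupled under palladium catalysis with the acyloxymethyl trifluoroborate A2 that carries ring B. Its weakest steps would be:
- the sp2–sp3 coupling itself, which has no close precedent for an aroyloxymethyl boron reagent and would expose an aryl ester, an aldehyde and free phenols to hot aqueous carbonate;
- the carboxylation of an ortho-chloro aryllithium, which could lose LiCl to an aryne;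
- the cleavage of a hindered methyl ester and of two methyl ethers, which would add length without adding complexity.

**Strategy.** The route rests on making ring A last, by a Diels–Alder benzannulation. The bis-silyl dienol ether of methyl 2-methylacetoacetate (C2–C5, with the 2,4-dioxygen pattern and the C3 methyl) adds to an acetylenic ester whose propargylic carbon already carries the complete ring B ester. The alkyne carbons become C1 and C6 of ring A, so one operation forms two ring C–C bonds and sets the ester, both hydroxyls, the C-methyl group and the acyloxymethyl arm. The aryl–CH2 and benzylic C–O bonds exist before the arene does: no cross-coupling, no aryllithium, no ether or hindered-ester cleavage, and no free ortho-hydroxymethyl benzoate that could close to a phthalide.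

Key step: step 5

Assumption: methyl 4-bromobut-2-ynoate 2 is taken as a commercial reagent, and ring B enters as commercial orsellinic acid 1, because the ring-forming chemistry is reserved for ring A.

**Step 1**
Reactants: 1 orsellinic acid (2,4-dihydroxy-6-methylbenzoic acid); 2 methyl 4-bromobut-2-ynoate
Product: 3 4-methoxy-4-oxobut-2-yn-1-yl 2,4-dihydroxy-6-methylbenzoate
Conditions: KHCO3 (1.05 equiv), DMF, 0 °C, 30 min; 2 (1.0 equiv), 0 °C to rt
Reagents that add atoms: none
Why: carboxylate O-alkylation (SN2 at a propargylic bromide), in which hydrogencarbonate deprotonates only the carboxylic acid, so the phenols should neither alkylate nor add to the triple bond, and the linear alkyne keeps the new ester oxygen away from the methyl ester.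

**Step 2**
Reactants: 3 4-methoxy-4-oxobut-2-yn-1-yl 2,4-dihydroxy-6-methylbenzoate
Product: 5 4-methoxy-4-oxobut-2-yn-1-yl 3-formyl-2,4-dihydroxy-6-methylbenzoate, via chloro(methoxy)methyl arene 4 (not isolated)
Conditions: TiCl4 (3 equiv), Cl2CHOMe (1.3 equiv), CH2Cl2, −10 to 0 °C, 2 h; 1 M HCl/ice; chromatography
Reagents that add atoms: dichloromethyl methyl ether, COC(Cl)Cl; water, O
Why: Rieche formylation, in which the titanium phenoxides should deliver the electrophile to C3, the carbon flanked by both oxygens, the racemic α-chloro ether 4 is hydrolysed on work-up, the internal ynoate is a poor chloride acceptor at 0 °C, and any 5-formyl isomer would be separated.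

**Step 3**
Reactants: 6 methyl 2-methyl-3-oxobutanoate
Product: 7 methyl 2-methyl-3-(trimethylsilyloxy)but-2-enoate (E/Z mixture)
Conditions: Me3SiCl (1.5 equiv), Et3N (1.6 equiv), hexane, rt, 48 h; filter under Ar, distil
Reagents that add atoms: chlorotrimethylsilane, C[Si](C)(C)Cl
Why: silyl enol ether formation by O-silylation of the β-keto ester enol; the double-bond geometry does not matter because both isomers give the same dienolate in the next step.

**Step 4**
Reactants: 7 methyl 2-methyl-3-(trimethylsilyloxy)but-2-enoate
Product: 8 1-methoxy-2-methyl-1,3-bis(trimethylsilyloxy)buta-1,3-diene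
Conditions: LiN(i-Pr)2 (1.2 equiv), THF, −78 °C, 1 h; Me3SiCl (1.3 equiv), −78 °C to rt; concentrate, take up in hexane, filter under Ar, use at once
Reagents that add atoms: chlorotrimethylsilane, C[Si](C)(C)Cl
Why: γ-deprotonation of the silyl enol ether ester (only the vinylogous methyl is acidic) and O-silylation of the ester dienolate give the 2-methyl analogue of the Chan diene; the ketene acetal geometry is of no consequence.

**Step 5**
Reactants: 5 4-methoxy-4-oxobut-2-yn-1-yl 3-formyl-2,4-dihydroxy-6-methylbenzoate; 8 1-methoxy-2-methyl-1,3-bis(trimethylsilyloxy)buta-1,3-diene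
Product: 11 methyl 6-{[(3-formyl-2,4-dihydroxy-6-methylbenzoyl)oxy]methyl}-2,4-dihydroxy-3-methylbenzoate, via bis(trimethylsilyl) ether 9 (not isolated), via cyclohexa-1,4-diene cycloadduct 10 (not isolated)
Conditions: N,O-bis(trimethylsilyl)acetamide (2.5 equiv), toluene, 40 °C, 1 h; 8 (2 equiv), 80 °C, 16 h, Ar; then 1 M HCl, THF, 0 °C to rt
Reagents that add atoms: none
Why: Normal-electron-demand Diels–Alder reaction followed by aromatisation: after the silyl amide has capped both phenols as silyl ethers 9 (so that they can neither protonate the diene nor activate the aldehyde by hydrogen bonding), the terminal CH2 of diene 8, its most nucleophilic carbon, bonds to the β-carbon of the ynoate (the one bearing the CH2O arm) and the ketene acetal carbon bonds to the α-carbon, giving cyclohexa-1,4-diene 10. Acid then removes the silyl groups and the mixed ketal carbon loses methanol, which aromatises the ring to the 2,4-dihydroxybenzoate. The closest known reaction type is the cycloaddition of 1-alkoxy-1,3-bis(silyloxy)buta-1,3-dienes (Chan and Brassard dienes) with acetylenic esters to give resorcylates. Ring A is closed by an intermolecular [4+2] cycloaddition that forms its C1–C2 and C5–C6 bonds; the ketal carbon of 10 is a racemic stereocentre that is destroyed on aromatisation, so nothing has to be controlled. The step needs regioselectivity, which the matched polarisation of the ester-bearing alkyne and the oxygen-rich diene should secure, and chemoselectivity for the triple bond over the aldehyde, which the absence of any Lewis acid and the two flanking silyloxy groups should secure.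

## Compound list

1 | orsellinic acid (2,4-dihydroxy-6-methylbenzoic acid) | Cc1cc(O)cc(O)c1C(=O)O | starting material
2 | methyl 4-bromobut-2-ynoate | COC(=O)C#CCBr | starting material
3 | 4-methoxy-4-oxobut-2-yn-1-yl 2,4-dihydroxy-6-methylbenzoate | COC(=O)C#CCOC(=O)c1c(C)cc(O)cc1O | intermediate
4 | 4-methoxy-4-oxobut-2-yn-1-yl 3-[chloro(methoxy)methyl]-2,4-dihydroxy-6-methylbenzoate (racemic, not isolated) | COC(Cl)c1c(O)cc(C)c(C(=O)OCC#CC(=O)OC)c1O | intermediate
5 | 4-methoxy-4-oxobut-2-yn-1-yl 3-formyl-2,4-dihydroxy-6-methylbenzoate | COC(=O)C#CCOC(=O)c1c(C)cc(O)c(C=O)c1O | intermediate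
6 | methyl 2-methyl-3-oxobutanoate (racemic) | COC(=O)C(C)C(C)=O | starting material
7 | methyl 2-methyl-3-(trimethylsilyloxy)but-2-enoate (E/Z mixture) | COC(=O)C(C)=C(C)O[Si](C)(C)C | intermediate
8 | 1-methoxy-2-methyl-1,3-bis(trimethylsilyloxy)buta-1,3-diene (ketene acetal geometry not defined) | COC(O[Si](C)(C)C)=C(C)C(=C)O[Si](C)(C)C | intermediate
9 | 4-methoxy-4-oxobut-2-yn-1-yl 3-formyl-6-methyl-2,4-bis(trimethylsilyloxy)benzoate (not isolated) | COC(=O)C#CCOC(=O)c1c(C)cc(O[Si](C)(C)C)c(C=O)c1O[Si](C)(C)C | intermediate
10 | methyl 2-{[(3-formyl-6-methyl-2,4-bis(trimethylsilyloxy)benzoyl)oxy]methyl}-6-methoxy-5-methyl-4,6-bis(trimethylsilyloxy)cyclohexa-1,4-diene-1-carboxylate (racemic, not isolated) | COC(=O)C1=C(COC(=O)c2c(C)cc(O[Si](C)(C)C)c(C=O)c2O[Si](C)(C)C)CC(O[Si](C)(C)C)=C(C)C1(OC)O[Si](C)(C)C | intermediate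
11 | methyl 6-{[(3-formyl-2,4-dihydroxy-6-methylbenzoyl)oxy]methyl}-2,4-dihydroxy-3-methylbenzoate | COC(=O)c1c(COC(=O)c2c(C)cc(O)c(C=O)c2O)cc(O)c(C)c1O | target

**Total steps:** 5. **Longest linear sequence:** 3 (steps 1, 2, 5 or steps 3, 4, 5).

**Steps most likely to fail** (given in the order in which the fallbacks build on each other):

1. Step 2, the formylation. Chloride could add to the Lewis-acid-activated triple bond, and the formyl group could enter at C5 in competition with C3. The fallback sets out from 1 and comes back at 5, with the formyl group introduced before the alkyne is present. Acid 1 would be converted with benzyl bromide and KHCO3 in DMF into benzyl 2,4-dihydroxy-6-methylbenzoate F1. F1 would be formylated (TiCl4, Cl2CHOMe, CH2Cl2, 0 °C) and freed from any isomer by crystallisation to give benzyl 3-formyl-2,4-dihydroxy-6-methylbenzoate F2. Hydrogenolysis (H2, Pd/C, EtOAc, rt) would give haematommic acid F3, and alkylation of its potassium carboxylate with bromide 2 (KHCO3, DMF, rt) would rejoin the route at 5.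

2. Step 5, the cycloaddition. The ketene acetal terminus of 8 could attack the aldehyde (aldol or hetero-Diels–Alder pathway) in place of the triple bond, or the first C–C bond could form without ring closure. The fallback sets out from 2 and 8 and comes back at 11: the ring would be built on a dienophile that holds no aldehyde, and the ester bond made afterwards. Diene 8 and bromide 2 (toluene, 80 °C; then 1 M HCl, THF) would give methyl 6-(bromomethyl)-2,4-dihydroxy-3-methylbenzoate F4, whose benzylic carbon is meta to both hydroxyls and so cannot form a quinone methide. Displacement of its bromide by the potassium salt of haematommic acid F3 (KHCO3, DMF, rt; F3 as made in the fallback above) would give 11.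

3. Step 1, the esterification. The 4-hydroxyl could be alkylated, oxygen nucleophiles could add to the electron-poor triple bond, or base could isomerise the bromide to an allene. The fallback sets out from 1 and comes back at 3: the alcohol and not a halide would be activated, without base. Methyl 4-hydroxybut-2-ynoate F5 would be coupled with acid 1 under Mitsunobu conditions (P(3-ClC6H4)3, diisopropyl azodicarboxylate, THF, 0 °C, betaine formed before the substrates are added), the carboxylic acid being by far the most acidic pronucleophile, to give 3.

## Further compounds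

F1 | step 2 | benzyl 2,4-dihydroxy-6-methylbenzoate | Cc1cc(O)cc(O)c1C(=O)OCc1ccccc1
F2 | step 2 | benzyl 3-formyl-2,4-dihydroxy-6-methylbenzoate | Cc1cc(O)c(C=O)c(O)c1C(=O)OCc1ccccc1
F3 | step 2 | haematommic acid (3-formyl-2,4-dihydroxy-6-methylbenzoic acid) | Cc1cc(O)c(C=O)c(O)c1C(=O)O
F4 | step 5 | methyl 6-(bromomethyl)-2,4-dihydroxy-3-methylbenzoate | COC(=O)c1c(CBr)cc(O)c(C)c1O
F5 | step 1 | methyl 4-hydroxybut-2-ynoate | COC(=O)C#CCO
A1 | direct plan | methyl 6-chloro-2,4-dihydroxy-3-methylbenzoate | COC(=O)c1c(Cl)cc(O)c(C)c1O
A2 | direct plan | potassium trifluoro{[(3-formyl-2,4-dihydroxy-6-methylbenzoyl)oxy]methyl}borate | [K+].F[B-](F)(F)COC(=O)c1c(C)cc(O)c(C=O)c1O
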